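**Retrosynthetic overview**
1. Numbering: ring O1, C2 (side chain), C3, C4 (C=O), C5, C6; side chain C1'–C3'. The plan rests on the C1' gem-dibromide next to ring C2 of the single 4-pyranone ring. A carbon with two C–Br bonds is at ketone oxidation level, so both bonds are traced back to the C1' carbonyl of a 2-propanoyl pyranone through its N-silyl hydrazone.
2. The three ring C–Br bonds are disconnected first. They go on after the side chain: substitution at C3 and C5, then bromine addition and HBr loss across C5=C6 for C6.
3. The ketone comes from comanic acid: the C1'–C2' bond is made from ethylmagnesium bromide and the Weinreb amide of the C2 carboxyl group.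
4. Ring order: no ring is formed; the pyranone is bought intact in comanic acid and carried through.

Key step: step 4

Remark: all names use the numbering above; by lowest-locant rules the target is 2,3,5-tribromo-6-(1,1-dibromopropyl)-4H-pyran-4-one, and it has no stereocentre.

**Step 1**
Reactants: 1 comanic acid (4-oxo-4H-pyran-2-carboxylic acid)
Product: 3 N-methoxy-N-methyl-4-oxo-4H-pyran-2-carboxamide, via comanoyl chloride 2 (not isolated)
Conditions: (COCl)2 (1.2 equiv), DMF (cat.), CH2Cl2, 0 → 23 °C; concentrate; MeNH(OMe)·HCl (1.1 equiv), pyridine (2.5 equiv), CH2Cl2, 0 °C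
Reagents that add atoms: oxalyl chloride, O=C(Cl)C(=O)Cl (supplies the chlorine of 2 only); N,O-dimethylhydroxylamine hydrochloride, CNOC.Cl
Why: Amide formation by acyl substitution through the acid chloride: chloride 2 should acylate the weakly basic N,O-dimethylhydroxylamine much faster than this secondary amine can add at C6 of the pyranone.

**Step 2**
Reactants: 3 N-methoxy-N-methyl-4-oxo-4H-pyran-2-carboxamide; 4 ethylmagnesium bromide
Product: 6 2-propanoyl-4H-pyran-4-one, via magnesium hemiaminal chelate 5 (not isolated)
Conditions: EtMgBr (1.1 equiv, dropwise), THF, −78 °C; cold 1 M HCl quench at −78 °C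
Reagents that add atoms: none
Why: Weinreb ketone synthesis: the five-membered magnesium chelate 5 should hold the adduct until work-up, and at −78 °C with a near-stoichiometric charge the amide carbonyl on the electron-poor ring should react ahead of the vinylogous-ester C4 carbonyl and ahead of conjugate addition at C6.

**Step 3**
Reactants: 6 2-propanoyl-4H-pyran-4-one; 7 1,2-bis(tert-butyldimethylsilyl)hydrazine
Product: 8 2-propanoyl-4H-pyran-4-one N-(tert-butyldimethylsilyl)hydrazone (C=N isomer mixture)
Conditions: 7 (1.2 equiv), Sc(OTf)3 (1 mol%), CHCl3, 23 → 55 °C; volatiles removed under high vacuum; crude 8 used directly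
Reagents that add atoms: none
Why: Lewis-acid-catalysed condensation of a ketone with a bis-silyl hydrazine (N-silyl hydrazone formation with loss of silanol): the C1' ketone is far more electrophilic than the C4 carbonyl and the silylated nitrogen is too weak a nucleophile to add at C6, so the ring should not be opened as it would be by free hydrazine; the C=N geometry does not matter because C1' ends as a CBr2 centre.

**Step 4**
Reactants: 8 2-propanoyl-4H-pyran-4-one N-(tert-butyldimethylsilyl)hydrazone
Product: 11 2-(1,1-dibromopropyl)-4H-pyran-4-one, via free hydrazone 9 (not isolated), via diazo compound 10 (not isolated)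
Conditions: CuBr2 (6 equiv), Et3N (3 equiv), MeOH, 0 °C, slow addition of 8 in THF; then 23 °C
Reagents that add atoms: copper dibromide, Br[Cu]Br
Why: Methanolysis of the N–Si bond should release hydrazone 9, which CuBr2 and Et3N oxidise in two one-electron steps to diazoalkane 10, a vinylogous diazoketone whose C1' charge is delocalised through C2=C3 onto the C4 carbonyl; C1' then takes a bromine from further CuBr2 to give an α-bromo diazonium ion, and loss of N2 with bromide return inside the copper bromide ion pair forms the second C1'–Br bond. The closest known reaction type is the conversion of ketone hydrazones and their N-silyl derivatives into gem-dihalides by copper dihalides and a tertiary amine. No ring is closed and no stereocentre arises, since C1' ends with two identical bromines. The step needs the gem-dibromide in preference to the 1-bromopropenyl compound formed by loss of a C2' proton: a C1' cation would sit on C2, the β-carbon of the enone, so it should never be free and bromide capture in the bromide-rich medium should outrun deprotonation. It also needs an intact pyranone: no hydrazine or primary amine is present to add at C6, Et3N is non-nucleophilic, and slow addition at 0 °C keeps 10 dilute so that azine formation, protonation by methanol and 1,5-electrocyclisation onto C3 should stay minor.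

**Step 5**
Reactants: 11 2-(1,1-dibromopropyl)-4H-pyran-4-one
Product: 13 3,5-dibromo-2-(1,1-dibromopropyl)-4H-pyran-4-one, via 5-bromo pyranone 12 (not isolated)
Conditions: Br2 (2.5 equiv), NaOAc (3 equiv), AcOH, 23 → 50 °C, dark
Reagents that add atoms: bromine, BrBr
Why: Electrophilic substitution (halogenation of a 4-pyranone at the carbons α to its carbonyl): C3 and C5 are the nucleophilic carbons of the two enol-ether units, bromine attack gives an O1-stabilised oxocarbenium ion that loses the ring proton to acetate, the open C5 should react first (12) and the crowded C3 second, while C1' has no hydrogen and C2' is inert to ionic bromination in the dark.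

**Step 6**
Reactants: 13 3,5-dibromo-2-(1,1-dibromopropyl)-4H-pyran-4-one
Product: 15 3,5,6-tribromo-2-(1,1-dibromopropyl)-4H-pyran-4-one, via bromine adduct 14 (not isolated)
Conditions: Br2 (5 equiv), CHCl3, 23–40 °C, dark; evaporate; i-Pr2NEt (1.2 equiv), CH2Cl2, −20 → 0 °C
Reagents that add atoms: bromine, BrBr
Why: Bromine addition–dehydrobromination: Br2 should add only across C5=C6 (bromine to C5, bromide to the O1-stabilised C6 cation; C2=C3 is tetrasubstituted and shielded), and the hindered amine then removes C6–H anti to one C5–Br as in the dehydrobromination of an α-bromo ketone, restoring the pyranone; the C6 stereocentre of 14 forms racemic and is erased.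

**Compound list**
1 | comanic acid (4-oxo-4H-pyran-2-carboxylic acid) | O=C(O)c1cc(=O)cco1 | starting material
2 | comanoyl chloride (4-oxo-4H-pyran-2-carbonyl chloride) | O=C(Cl)c1cc(=O)cco1 | intermediate (not isolated)
3 | N-methoxy-N-methyl-4-oxo-4H-pyran-2-carboxamide | CON(C)C(=O)c1cc(=O)cco1 | intermediate
4 | ethylmagnesium bromide | CC[Mg]Br | starting material
5 | bromomagnesium alkoxide of 1-[methoxy(methyl)amino]-1-(4-oxo-4H-pyran-2-yl)propan-1-ol (chelate) | CCC(O[Mg]Br)(N(C)OC)c1cc(=O)cco1 | intermediate (not isolated)
6 | 2-propanoyl-4H-pyran-4-one | CCC(=O)c1cc(=O)cco1 | intermediate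
7 | 1,2-bis(tert-butyldimethylsilyl)hydrazine | CC(C)(C)[Si](C)(C)NN[Si](C)(C)C(C)(C)C | starting material
8 | 2-propanoyl-4H-pyran-4-one N-(tert-butyldimethylsilyl)hydrazone (C=N geometry undefined) | CCC(=NN[Si](C)(C)C(C)(C)C)c1cc(=O)cco1 | intermediate
9 | 2-propanoyl-4H-pyran-4-one hydrazone | CCC(=NN)c1cc(=O)cco1 | intermediate (not isolated)
10 | 2-(1-diazopropyl)-4H-pyran-4-one | CCC(=[N+]=[N-])c1cc(=O)cco1 | intermediate (not isolated)
11 | 2-(1,1-dibromopropyl)-4H-pyran-4-one | CCC(Br)(Br)c1cc(=O)cco1 | intermediate
12 | 5-bromo-2-(1,1-dibromopropyl)-4H-pyran-4-one | CCC(Br)(Br)c1cc(=O)c(Br)co1 | intermediate (not isolated)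
13 | 3,5-dibromo-2-(1,1-dibromopropyl)-4H-pyran-4-one | CCC(Br)(Br)c1occ(Br)c(=O)c1Br | intermediate
14 | 2,3,3,5-tetrabromo-6-(1,1-dibromopropyl)-2,3-dihydro-4H-pyran-4-one (racemic; the C5=C6 adduct of 13) | CCC(Br)(Br)C1=C(Br)C(=O)C(Br)(Br)C(Br)O1 | intermediate (not isolated)
15 | 3,5,6-tribromo-2-(1,1-dibromopropyl)-4H-pyran-4-one (= 2,3,5-tribromo-6-(1,1-dibromopropyl)-4H-pyran-4-one) | CCC(Br)(Br)c1oc(Br)c(Br)c(=O)c1Br | target

**Total step count:** 6 steps.
**Longest linear sequence:** 6 steps, from comanic acid 1.

**Steps most likely to fail**

Step 6. Addition of bromine to the deactivated and crowded C5=C6 bond may be slow or may reverse. On base treatment the adduct may lose Br2 (amine attack at a C5 bromine) in place of HBr, or the side chain may undergo elimination. The fallback sets out from 13 and returns at 15. It replaces addition–elimination by C–H metalation: the only ring hydrogen, C6–H, flanked by O1 and C5–Br, is removed with TMPZnCl·LiCl (MgCl2 as Lewis acid at the C4 carbonyl, THF, −30 → 0 °C). This should give [3,5-dibromo-6-(1,1-dibromopropyl)-4-oxo-4H-pyran-2-yl]zinc chloride F1, which is quenched with Br2 at −40 °C to give 15. Zincation of 4-pyranones next to the ring oxygen with TMP zinc amides followed by halogen trapping is known chemistry.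

Step 4. Proton loss from C2' at the bromo-diazonium stage would give the vinyl bromide. The diazo intermediate may also be protonated by methanol or cyclise onto C3. The fallback sets out from ketone 6 and returns at 11. It avoids both the diazo compound and any C1' cation. Luche reduction (NaBH4, CeCl3·7H2O, MeOH, −40 °C) should give racemic 2-(1-hydroxypropyl)-4H-pyran-4-one F2. An Appel reaction (CBr4, PPh3, CH2Cl2, 0 °C) should give racemic 2-(1-bromopropyl)-4H-pyran-4-one F3. Wohl–Ziegler bromination (NBS, AIBN cat., PhCF3, 80 °C) then puts the second bromine on the same carbon, whose radical is stabilised by the first bromine and by conjugation with C2=C3, to give 11.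

Step 2. The Grignard reagent may add to the pyranone (at the C4 carbonyl or in conjugate fashion at C6) in competition with the amide. The fallback sets out from comanic acid 1 by way of chloride 2 and returns at ketone 6. It uses an organozinc reagent, which does not add to the ring. Chloride 2 with EtSH and pyridine (CH2Cl2, 0 °C) should give S-ethyl 4-oxo-4H-pyran-2-carbothioate F4. Fukuyama coupling (EtZnI, PdCl2(PPh3)2 cat., toluene/THF, 23 °C) then gives 6.

**Further compounds**
F1 | step 6 | [3,5-dibromo-6-(1,1-dibromopropyl)-4-oxo-4H-pyran-2-yl]zinc chloride | CCC(Br)(Br)c1oc([Zn]Cl)c(Br)c(=O)c1Br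
F2 | step 4 | 2-(1-hydroxypropyl)-4H-pyran-4-one (racemic) | CCC(O)c1cc(=O)cco1
F3 | step 4 | 2-(1-bromopropyl)-4H-pyran-4-one (racemic) | CCC(Br)c1cc(=O)cco1
F4 | step 2 | S-ethyl 4-oxo-4H-pyran-2-carbothioate | CCSC(=O)c1cc(=O)cco1
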